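**Retrosynthetic overview**

1. The strategy rests on the side chain C1'(OAc)–C2'H2–C3'H=C4'(CH3)–C5'H2OAc: its Z-alkene (C2' cis to C5') and both oxygens are the ring-opened, reduced form of a 3-methyl-5,6-dihydropyran-2-one (ring O–C1'–C2'–C3'=C4'–C5').
2. Target ⇒ ene-diol ⇒ lactone 31 ⇒ epoxy aldehyde 27 + silyl dienolate 30 of ethyl tiglate; one copper-catalysed vinylogous aldol–lactonisation forms C1'–C2' and the lactone C–O bond.
3. 27 ⇒ C4–C5 epoxidation, C8 methylenation and a B-alkyl Suzuki closure of the nine-membered ring at C5–C6 on a trans-1,2-disubstituted cyclobutane.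
4. Cyclobutane (C1, C9, C10, C11) ⇒ Wolff contraction of a 2-diazocyclopentanone; C1 from a cuprate addition anti to CH2OTBDPS; C11 from an asymmetric conjugate phenylation of 3-methylcyclopent-2-en-1-one (phenyl = latent C1').
5. Ring order: cyclopentanone → cyclobutane → nine-membered carbocycle → oxirane → dihydropyranone (opened again at the end).

Key step: step 20

Remark on numbering: the core carries caryophyllane numbers (C1 and C9 ring fusion, C4–C5 epoxide, C8 bearing the exocyclic CH2, C10 cyclobutane CH2, C11 quaternary carbon); the side chain is C1'–C5'; TBDPS = tert-butyldiphenylsilyl.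

Assumption: (S)-t-BuPyOx is taken to give the (R)-ketone 2; if a model reaction shows the opposite sense for this ligand, its antipode is used and nothing else changes. The enantiomer of Tol-BINAP that directs the dienolate to the Si face of aldehyde 27, as judged from a model reaction, is used in step 20.

**Route**

Step 1
Reactants: 1 3-methylcyclopent-2-en-1-one
Product: 2 (R)-3-methyl-3-phenylcyclopentan-1-one
Conditions: PhB(OH)2, Pd(OCOCF3)2 (5 mol%), (S)-t-BuPyOx (6 mol%), NH4PF6, H2O, ClCH2CH2Cl, 40 °C
Reagents that add atoms: phenylboronic acid, OB(O)c1ccccc1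
Why: Palladium-catalysed asymmetric conjugate addition of an arylboronic acid to a β-substituted cyclic enone should create the quaternary carbon (the future C11) under control of the pyridine–oxazoline ligand, the phenyl group serving as a robust latent carboxyl (C1').

Step 2
Reactants: 2 (R)-3-methyl-3-phenylcyclopentan-1-one
Product: 3 (R)-1-methyl-3-oxocyclopentane-1-carboxylic acid
Conditions: RuCl3·xH2O (5 mol%), NaIO4, CCl4/MeCN/H2O, rt
Reagents that add atoms: sodium periodate, [Na+].[O-]I(=O)(=O)=O; water, O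
Why: RuO4-mediated oxidative degradation of the arene (catalytic RuCl3 with periodate) should turn the phenyl ring into the carboxylic acid without touching the quaternary stereocentre or the ketone.

Step 3
Reactants: 3 (R)-1-methyl-3-oxocyclopentane-1-carboxylic acid
Product: 4 (3R)-3-(hydroxymethyl)-3-methylcyclopentan-1-ol (both C1 epimers)
Conditions: LiAlH4, THF, 0 °C to reflux; aqueous NaOH work-up
Reagents that add atoms: none
Why: Hydride reduction of acid and ketone should give the diol; the new carbinol centre is of no consequence because it is reoxidised in step 5.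

Step 4
Reactants: 4 (3R)-3-(hydroxymethyl)-3-methylcyclopentan-1-ol
Product: 5 (3R)-3-{[tert-butyl(diphenyl)silyl]oxymethyl}-3-methylcyclopentan-1-ol (both C1 epimers)
Conditions: TBDPSCl (1.05 equiv), imidazole, CH2Cl2, 0 °C
Reagents that add atoms: tert-butyl(chloro)diphenylsilane, CC(C)(C)[Si](Cl)(c1ccccc1)c1ccccc1
Why: Silylation with the bulky chlorosilane should select the primary over the secondary hydroxyl and installs the large CH2OTBDPS group that later shields one ring face.

Step 5
Reactants: 5 (3R)-3-{[tert-butyl(diphenyl)silyl]oxymethyl}-3-methylcyclopentan-1-ol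
Product: 7 (S)-4-{[tert-butyl(diphenyl)silyl]oxymethyl}-4-methylcyclopent-2-en-1-one, via ketone 6 (not isolated)
Conditions: IBX (3.5 equiv), DMSO, 25 °C then 75 °C
Reagents that add atoms: none
Why: IBX oxidation of the alcohol followed by IBX-mediated α,β-dehydrogenation should give the enone, the double bond being able to form only on the side away from the quaternary carbon.

Step 6
Reactants: 7 (S)-4-{[tert-butyl(diphenyl)silyl]oxymethyl}-4-methylcyclopent-2-en-1-one and 8 (4-bromobut-1-yn-1-yl)trimethylsilane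
Product: 10 trimethyl{[(3S,4S)-4-{[tert-butyl(diphenyl)silyl]oxymethyl}-4-methyl-3-[4-(trimethylsilyl)but-3-yn-1-yl]cyclopent-1-en-1-yl]oxy}silane (chain trans to CH2OTBDPS), via Grignard reagent 9 (not isolated)
Conditions: 8, Mg, THF, rt; then 7, CuBr·SMe2 (10 mol%), TMSCl, DMPU, THF, −78 °C; Et3N/pentane work-up
Reagents that add atoms: chlorotrimethylsilane, C[Si](C)(C)Cl
Why: Copper-catalysed conjugate addition of the Grignard reagent with silyl trapping should deliver the chain to the β-carbon anti to the bulky silyloxymethyl group (cis to methyl), setting C1 relative to C11 and giving the regiodefined enol ether.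

Step 7
Reactants: 10 silyl enol ether
Product: 13 (3R,4S)-4-{[tert-butyl(diphenyl)silyl]oxymethyl}-2-diazo-4-methyl-3-[4-(trimethylsilyl)but-3-yn-1-yl]cyclopentan-1-one, via lithium enolate 11 (not isolated), via trifluoroacetyl ketone 12 (not isolated)
Conditions: MeLi, THF, 0 °C; CF3CO2CH2CF3, −78 °C; then MsN3, Et3N, H2O, MeCN, rt
Reagents that add atoms: methanesulfonyl azide, CS(=O)(=O)N=[N+]=[N-]
Why: Regiospecific release of the lithium enolate, Claisen trifluoroacetylation and detrifluoroacetylative (Regitz-type) diazo transfer should place the diazo group on the carbon that becomes C9, with no stereocentre involved.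

Step 8
Reactants: 13 diazo ketone
Product: 15 methyl (2S,3S)-3-{[tert-butyl(diphenyl)silyl]oxymethyl}-3-methyl-2-[4-(trimethylsilyl)but-3-yn-1-yl]cyclobutane-1-carboxylate (C1 epimers), via ketene 14 (not isolated)
Conditions: hν (365 nm), MeOH, rt
Reagents that add atoms: methanol, CO
Why: The photochemical Wolff rearrangement (loss of N2 with 1,2-shift of the C10 methylene) should contract the ring to the cyclobutyl ketene, which methanol traps; C1 and C11 are untouched and the C9 epimer mixture is corrected in step 10.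

Step 9
Reactants: 15 methyl ester
Product: 16 (2S,3S)-3-{[tert-butyl(diphenyl)silyl]oxymethyl}-3-methyl-2-[4-(trimethylsilyl)but-3-yn-1-yl]cyclobutane-1-carbaldehyde (C1 epimers)
Conditions: i-Bu2AlH (DIBAL-H, 1.1 equiv), CH2Cl2, −78 °C; Rochelle salt
Reagents that add atoms: none
Why: Partial reduction of the ester by DIBAL at low temperature should stop at the aldehyde because the tetrahedral aluminate survives until work-up.

Step 10
Reactants: 16 aldehyde
Product: 17 (1R,2S,3S)-2-(but-3-yn-1-yl)-3-{[tert-butyl(diphenyl)silyl]oxymethyl}-3-methylcyclobutane-1-carbaldehyde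
Conditions: K2CO3, MeOH, rt
Reagents that add atoms: none
Why: Mild base should epimerise the enolisable aldehyde to the thermodynamically favoured trans-1,2-disubstituted cyclobutane (C9 R) and at the same time cleave the alkynyl C–Si bond by methanolysis.

Step 11
Reactants: 17 trans aldehyde
Product: 18 1-[(1R,2S,3S)-2-(but-3-yn-1-yl)-3-{[tert-butyl(diphenyl)silyl]oxymethyl}-3-methylcyclobutyl]prop-2-en-1-ol (carbinol epimers)
Conditions: CH2=CHMgBr (3 equiv), THF, −78 to 0 °C; aq. NH4Cl
Reagents that add atoms: vinylmagnesium bromide, C=C[Mg]Br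
Why: Grignard 1,2-addition supplies C7 and C6; the C8 carbinol configuration is irrelevant since it is oxidised in step 14, and the excess reagent covers deprotonation of the alkyne.

Step 12
Reactants: 18 allylic alcohol
Product: 20 1-[(1R,2S,3S)-3-{[tert-butyl(diphenyl)silyl]oxymethyl}-2-[(3E)-4-iodo-3-methylbut-3-en-1-yl]-3-methylcyclobutyl]prop-2-en-1-ol (carbinol epimers), via vinylalane 19 (not isolated)
Conditions: Me3Al (4 equiv), Cp2ZrCl2 (0.3 equiv), CH2Cl2, 0 °C to rt; then I2, THF, −30 °C
Reagents that add atoms: trimethylaluminium, C[Al](C)C; iodine, II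
Why: Zirconium-catalysed Negishi carboalumination should add methyl and aluminium syn across the terminal alkyne with methyl on the internal carbon, and iodinolysis with retention gives the (E)-vinyl iodide that fixes the geometry of the future C4=C5 bond.

Step 13
Reactants: 20 vinyl iodide
Product: 22 (1S,9R,11S,4E)-11-{[tert-butyl(diphenyl)silyl]oxymethyl}-4,11-dimethylbicyclo[7.2.0]undec-4-en-8-ol (C8 epimers), via alkylborane 21 (not isolated)
Conditions: 9-BBN (2.5 equiv), THF, rt; then slow addition to PdCl2(dppf) (15 mol%), AsPh3, Cs2CO3, DMF/THF/H2O, 60 °C, high dilution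
Reagents that add atoms: none
Why: 9-BBN should hydroborate only the monosubstituted alkene at C6, and the intramolecular B-alkyl Suzuki–Miyaura coupling then forms C5–C6 with retention of the vinyl iodide geometry, a ring closure of the kind known for (E)-cyclononenes.

Step 14
Reactants: 22 bicyclic alcohol
Product: 23 (1S,9R,11S,4E)-11-{[tert-butyl(diphenyl)silyl]oxymethyl}-4,11-dimethylbicyclo[7.2.0]undec-4-en-8-one
Conditions: Dess–Martin periodinane, NaHCO3, CH2Cl2, 0 °C to rt
Reagents that add atoms: none
Why: Dess–Martin oxidation should convert both C8 epimers into one ketone.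

Step 15
Reactants: 23 ketone
Product: 24 (1S,9R,11S,4E)-11-{[tert-butyl(diphenyl)silyl]oxymethyl}-4,11-dimethyl-8-methylidenebicyclo[7.2.0]undec-4-ene
Conditions: Ph3PCH3Br, KOt-Bu, THF, 0 to 40 °C
Reagents that add atoms: methyltriphenylphosphonium bromide, C[P+](c1ccccc1)(c1ccccc1)c1ccccc1.[Br-]
Why: Wittig methylenation installs the exocyclic C8=CH2, and the trans ring fusion at the enolisable C9 should persist because it is the thermodynamically preferred one in this ring system.

Step 16
Reactants: 24 diene
Product: 25 (1S,4S,5S,9R,11S)-11-{[tert-butyl(diphenyl)silyl]oxymethyl}-4,5-epoxy-4,11-dimethyl-8-methylidenebicyclo[7.2.0]undecane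
Conditions: mCPBA (1.05 equiv), NaHCO3, CH2Cl2, −20 to 0 °C
Reagents that add atoms: 3-chloroperoxybenzoic acid, OOC(=O)c1cccc(Cl)c1
Why: In this Prilezhaev epoxidation the strained trisubstituted (E)-alkene should react far faster than the exocyclic methylene, and the peracid should attack the exposed outer face of the trans-cyclononene, as in the caryophyllene series, to set C4 and C5 as (S,S), any minor diastereomer being removed by chromatography.

Step 17
Reactants: 25 epoxy silyl ether
Product: 26 [(1S,4S,5S,9R,11S)-4,5-epoxy-4,11-dimethyl-8-methylidenebicyclo[7.2.0]undecan-11-yl]methanol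
Conditions: Bu4NF, THF, rt to 40 °C
Reagents that add atoms: none
Why: Fluoride cleavage of the silyl ether should leave the epoxide and the alkene untouched.

Step 18
Reactants: 26 epoxy alcohol
Product: 27 (1S,4S,5S,9R,11S)-4,5-epoxy-4,11-dimethyl-8-methylidenebicyclo[7.2.0]undecane-11-carbaldehyde
Conditions: Dess–Martin periodinane, NaHCO3, pyridine, CH2Cl2, 0 °C
Reagents that add atoms: none
Why: Buffered Dess–Martin oxidation should convert the neopentyl alcohol into the non-enolisable aldehyde while sparing the acid-sensitive epoxide.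

Step 19
Reactants: 28 ethyl tiglate
Product: 30 1-ethoxy-2-methyl-1-(trimethylsilyloxy)buta-1,3-diene, via lithium dienolate 29 (not isolated)
Conditions: LDA (i-Pr2NLi), DMPU, THF, −78 °C; TMSCl; distillation
Reagents that add atoms: chlorotrimethylsilane, C[Si](C)(C)Cl
Why: γ-Deprotonation of the tiglate and O-silylation of the extended enolate should give the silyl dienolate.

Step 20
Reactants: 27 epoxy core aldehyde and 30 silyl dienolate
Product: 31 (6S)-3-methyl-6-[(1S,4S,5S,9R,11S)-4,5-epoxy-4,11-dimethyl-8-methylidenebicyclo[7.2.0]undecan-11-yl]-5,6-dihydro-2H-pyran-2-one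
Conditions: Cu(OTf)2 (10 mol%), Tol-BINAP (11 mol%) of the handedness required for 31, Bu4N Ph3SiF2 (20 mol%), THF, 0 °C to rt
Reagents that add atoms: none
Why: The monovalent copper fluoride–Tol-BINAP complex formed from Cu(OTf)2, the bisphosphine and the fluoride source desilylates 30 to a copper dienolate, which adds through its γ-carbon to the aldehyde carbon C1' (bond C1'–C2'); the copper alkoxide then attacks the ethyl ester and expels ethoxide, which takes up the silyl group and regenerates the copper dienolate. The closest known reaction type is the copper-catalysed asymmetric vinylogous Mukaiyama aldol addition of ester-derived silyl dienolates to aldehydes with in situ lactonisation to 5,6-dihydropyran-2-ones. The dihydropyranone ring closes by 6-exo-trig O-acylation (lactone C5'–O bond), which only the Z-configured enoate can undergo, so the ring fixes the Z geometry of C3'=C4'. The new stereocentre C1' (S) should result from attack on the Si face of the aldehyde, chosen by the Tol-BINAP enantiomer and reinforced by the Felkin–Anh preference of the α-quaternary aldehyde (C1 as the large group anti to the nucleophile, the C11 methyl on the side of the incoming dienolate). The step needs γ- over α-regioselectivity, secured by the soft copper dienolate and its α-methyl group, and chemoselectivity for the aldehyde, secured by the almost neutral conditions that leave the epoxide and the exocyclic alkene alone and by the absence of α-hydrogens in 27.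

Step 21
Reactants: 31 lactone
Product: 33 (1S,3Z)-1-[(1S,4S,5S,9R,11S)-4,5-epoxy-4,11-dimethyl-8-methylidenebicyclo[7.2.0]undecan-11-yl]-4-methylpent-3-ene-1,5-diol, via lactol 32 (not isolated)
Conditions: i-Bu2AlH (DIBAL-H, 4 equiv), CH2Cl2, −78 to −10 °C; Rochelle salt
Reagents that add atoms: none
Why: DIBAL 1,2-reduction of the unsaturated lactone through the lactol should open the ring to the ene-diol with the Z-alkene untouched, the low temperature sparing the epoxide.

Step 22
Reactants: 33 diol
Product: 34 target diacetate CNP0256343.1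
Conditions: Ac2O, pyridine, DMAP (cat.), CH2Cl2, rt
Reagents that add atoms: acetic anhydride, CC(=O)OC(C)=O
Why: DMAP-catalysed acetylation should esterify the primary allylic and the hindered secondary hydroxyl without affecting the epoxide.

**Compound list**

1 | 3-methylcyclopent-2-en-1-one | CC1=CC(=O)CC1 | starting material
2 | (R)-3-methyl-3-phenylcyclopentan-1-one | O=C1C[C@](C)(c2ccccc2)CC1 | intermediate
3 | (R)-1-methyl-3-oxocyclopentane-1-carboxylic acid | O=C1C[C@](C)(C(=O)O)CC1 | intermediate
4 | (3R)-3-(hydroxymethyl)-3-methylcyclopentan-1-ol (C1 epimers) | OC1C[C@](C)(CO)CC1 | intermediate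
5 | (3R)-3-{[tert-butyl(diphenyl)silyl]oxymethyl}-3-methylcyclopentan-1-ol (C1 epimers) | OC1C[C@](C)(CO[Si](c2ccccc2)(c2ccccc2)C(C)(C)C)CC1 | intermediate
6 | (R)-3-{[tert-butyl(diphenyl)silyl]oxymethyl}-3-methylcyclopentan-1-one (not isolated) | O=C1C[C@](C)(CO[Si](c2ccccc2)(c2ccccc2)C(C)(C)C)CC1 | intermediate
7 | (S)-4-{[tert-butyl(diphenyl)silyl]oxymethyl}-4-methylcyclopent-2-en-1-one | O=C1C[C@](C)(CO[Si](c2ccccc2)(c2ccccc2)C(C)(C)C)C=C1 | intermediate
8 | (4-bromobut-1-yn-1-yl)trimethylsilane | C[Si](C)(C)C#CCCBr | starting material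
9 | [4-(trimethylsilyl)but-3-yn-1-yl]magnesium bromide (not isolated) | C[Si](C)(C)C#CCC[Mg]Br | intermediate
10 | trimethyl{[(3S,4S)-4-{[tert-butyl(diphenyl)silyl]oxymethyl}-4-methyl-3-[4-(trimethylsilyl)but-3-yn-1-yl]cyclopent-1-en-1-yl]oxy}silane | C[Si](C)(C)C#CCC[C@H]1C=C(O[Si](C)(C)C)C[C@]1(C)CO[Si](c2ccccc2)(c2ccccc2)C(C)(C)C | intermediate
11 | lithium enolate corresponding to 10 (not isolated) | C[Si](C)(C)C#CCC[C@H]1C=C(O[Li])C[C@]1(C)CO[Si](c2ccccc2)(c2ccccc2)C(C)(C)C | intermediate
12 | 2-(trifluoroacetyl) derivative of the (3S,4S)-ketone (C2 epimers or enol, not isolated) | C[Si](C)(C)C#CCC[C@H]1C(C(=O)C(F)(F)F)C(=O)C[C@]1(C)CO[Si](c2ccccc2)(c2ccccc2)C(C)(C)C | intermediate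
13 | (3R,4S)-4-{[tert-butyl(diphenyl)silyl]oxymethyl}-2-diazo-4-methyl-3-[4-(trimethylsilyl)but-3-yn-1-yl]cyclopentan-1-one | C[Si](C)(C)C#CCC[C@H]1C(=[N+]=[N-])C(=O)C[C@]1(C)CO[Si](c2ccccc2)(c2ccccc2)C(C)(C)C | intermediate
14 | ring-contracted cyclobutylidene ketene (not isolated) | C[Si](C)(C)C#CCC[C@H]1C(=C=O)C[C@]1(C)CO[Si](c2ccccc2)(c2ccccc2)C(C)(C)C | intermediate
15 | methyl (2S,3S)-3-{[tert-butyl(diphenyl)silyl]oxymethyl}-3-methyl-2-[4-(trimethylsilyl)but-3-yn-1-yl]cyclobutane-1-carboxylate (C1 epimers) | C[Si](C)(C)C#CCC[C@H]1C(C(=O)OC)C[C@]1(C)CO[Si](c2ccccc2)(c2ccccc2)C(C)(C)C | intermediate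
16 | (2S,3S)-3-{[tert-butyl(diphenyl)silyl]oxymethyl}-3-methyl-2-[4-(trimethylsilyl)but-3-yn-1-yl]cyclobutane-1-carbaldehyde (C1 epimers) | C[Si](C)(C)C#CCC[C@H]1C(C=O)C[C@]1(C)CO[Si](c2ccccc2)(c2ccccc2)C(C)(C)C | intermediate
17 | (1R,2S,3S)-2-(but-3-yn-1-yl)-3-{[tert-butyl(diphenyl)silyl]oxymethyl}-3-methylcyclobutane-1-carbaldehyde | C#CCC[C@H]1[C@H](C=O)C[C@]1(C)CO[Si](c2ccccc2)(c2ccccc2)C(C)(C)C | intermediate
18 | 1-[(1R,2S,3S)-2-(but-3-yn-1-yl)-3-{[tert-butyl(diphenyl)silyl]oxymethyl}-3-methylcyclobutyl]prop-2-en-1-ol (carbinol epimers) | C#CCC[C@H]1[C@H](C(O)C=C)C[C@]1(C)CO[Si](c2ccccc2)(c2ccccc2)C(C)(C)C | intermediate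
19 | (E)-vinylalane with the carbinol as its dimethylaluminium alkoxide (not isolated) | C[Al](C)/C=C(C)/CC[C@H]1[C@H](C(O[Al](C)C)C=C)C[C@]1(C)CO[Si](c2ccccc2)(c2ccccc2)C(C)(C)C | intermediate
20 | 1-[(1R,2S,3S)-3-{[tert-butyl(diphenyl)silyl]oxymethyl}-2-[(3E)-4-iodo-3-methylbut-3-en-1-yl]-3-methylcyclobutyl]prop-2-en-1-ol (carbinol epimers) | I/C=C(C)/CC[C@H]1[C@H](C(O)C=C)C[C@]1(C)CO[Si](c2ccccc2)(c2ccccc2)C(C)(C)C | intermediate
21 | C6 B-alkyl-9-BBN adduct of 20 with the carbinol as its 9-BBN borinate (not isolated) | I/C=C(C)/CC[C@H]1[C@H](C(OB2C3CCCC2CCC3)CCB2C3CCCC2CCC3)C[C@]1(C)CO[Si](c2ccccc2)(c2ccccc2)C(C)(C)C | intermediate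
22 | (1S,9R,11S,4E)-11-{[tert-butyl(diphenyl)silyl]oxymethyl}-4,11-dimethylbicyclo[7.2.0]undec-4-en-8-ol (C8 epimers) | OC1CC/C=C(C)/CC[C@H]2[C@H]1C[C@]2(C)CO[Si](c3ccccc3)(c3ccccc3)C(C)(C)C | intermediate
23 | (1S,9R,11S,4E)-11-{[tert-butyl(diphenyl)silyl]oxymethyl}-4,11-dimethylbicyclo[7.2.0]undec-4-en-8-one | O=C1CC/C=C(C)/CC[C@H]2[C@H]1C[C@]2(C)CO[Si](c3ccccc3)(c3ccccc3)C(C)(C)C | intermediate
24 | (1S,9R,11S,4E)-11-{[tert-butyl(diphenyl)silyl]oxymethyl}-4,11-dimethyl-8-methylidenebicyclo[7.2.0]undec-4-ene | C=C1CC/C=C(C)/CC[C@H]2[C@H]1C[C@]2(C)CO[Si](c3ccccc3)(c3ccccc3)C(C)(C)C | intermediate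
25 | (1S,4S,5S,9R,11S)-11-{[tert-butyl(diphenyl)silyl]oxymethyl}-4,5-epoxy-4,11-dimethyl-8-methylidenebicyclo[7.2.0]undecane | C=C1CC[C@@H]2O[C@@]2(C)CC[C@H]2[C@H]1C[C@]2(C)CO[Si](c3ccccc3)(c3ccccc3)C(C)(C)C | intermediate
26 | [(1S,4S,5S,9R,11S)-4,5-epoxy-4,11-dimethyl-8-methylidenebicyclo[7.2.0]undecan-11-yl]methanol | C=C1CC[C@@H]2O[C@@]2(C)CC[C@H]2[C@H]1C[C@]2(C)CO | intermediate
27 | (1S,4S,5S,9R,11S)-4,5-epoxy-4,11-dimethyl-8-methylidenebicyclo[7.2.0]undecane-11-carbaldehyde (epoxy core aldehyde) | C=C1CC[C@@H]2O[C@@]2(C)CC[C@H]2[C@H]1C[C@]2(C)C=O | intermediate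
28 | ethyl tiglate | C/C=C(\C)C(=O)OCC | starting material
29 | lithium dienolate of ethyl tiglate (not isolated) | C=CC(C)=C(OCC)O[Li] | intermediate
30 | 1-ethoxy-2-methyl-1-(trimethylsilyloxy)buta-1,3-diene | C=C/C(C)=C(/OCC)O[Si](C)(C)C | intermediate
31 | (6S)-3-methyl-6-[(1S,4S,5S,9R,11S)-4,5-epoxy-4,11-dimethyl-8-methylidenebicyclo[7.2.0]undecan-11-yl]-5,6-dihydro-2H-pyran-2-one | C=C1CC[C@@H]2O[C@@]2(C)CC[C@H]2[C@H]1C[C@]2(C)[C@@H]1CC=C(C)C(=O)O1 | intermediate
32 | lactol of 31 (C5' epimers, not isolated) | C=C1CC[C@@H]2O[C@@]2(C)CC[C@H]2[C@H]1C[C@]2(C)[C@@H]1CC=C(C)C(O)O1 | intermediate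
33 | (1S,3Z)-1-[(1S,4S,5S,9R,11S)-4,5-epoxy-4,11-dimethyl-8-methylidenebicyclo[7.2.0]undecan-11-yl]-4-methylpent-3-ene-1,5-diol | C=C1CC[C@@H]2O[C@@]2(C)CC[C@H]2[C@H]1C[C@]2(C)[C@H](C/C=C(/C)CO)O | intermediate
34 | CNP0256343.1, the (1'S,3'Z)-1',5'-diacetate with (1S,4S,5S,9R,11S) core | C=C1CC[C@@H]2O[C@@]2(C)CC[C@H]2[C@H]1C[C@]2(C)[C@H](C/C=C(/C)COC(C)=O)OC(C)=O | target

**Step count and risks**

Total step count: 22. Longest linear sequence: 21 steps (steps 1–18 and 20–22); step 19 is a one-step side branch.

Steps most likely to fail: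

Step 20. The addition to the neopentyl-type aldehyde may be slow or incomplete, the dienolate may attack through its α-carbon, the aldolate may fail to lactonise, or the catalyst may not override a mismatched facial preference. The fallback sets out from 27 and returns to the route at 31. Asymmetric allylboration of 27 with (−)-B-allyldiisopinocampheylborane (the enantiomer expected to attack the Si face, in line with the Felkin–Anh preference) should give the (1'S)-homoallylic alcohol F1. Acylation with methacryloyl chloride (Et3N, DMAP) gives the methacrylate F2. Ring-closing metathesis with the second-generation Grubbs catalyst then forms C3'=C4' inside the six-membered ring and delivers lactone 31.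

Step 13. Intermolecular coupling, protodeboronation or β-hydride elimination may outrun closure of the strained nine-membered ring. The fallback sets out from 20 and returns at 23. It replaces the hydroboration–transmetalation sequence by an intramolecular Heck reaction (Pd(OAc)2, Bu4NCl, NaHCO3, DMF, high dilution). The vinylpalladium species is expected to add to the terminal carbon C6 of the allylic alcohol, and β-hydride elimination toward C8 gives the enol and hence ketone 23 directly. This fallback makes no new compound (F0).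

Step 6. The facial discrimination between the C11 methyl and the CH2OTBDPS group may be insufficient, which would give a mixture at C1. The fallback sets out from 7 and 8 and returns at 10. Bromide 8 is converted with NaI into (4-iodobut-1-yn-1-yl)trimethylsilane F3 and then with Et2Zn into bis[4-(trimethylsilyl)but-3-yn-1-yl]zinc F4. F4 is added to 7 with Cu(OTf)2 and a chiral phosphoramidite ligand chosen to reinforce attack anti to CH2OTBDPS, so that the catalyst and not only the substrate decides the face. Trapping of the zinc enolate with TMSOTf gives 10.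

Further compounds
F1 | step 20 | (1S)-1-[(1S,4S,5S,9R,11S)-4,5-epoxy-4,11-dimethyl-8-methylidenebicyclo[7.2.0]undecan-11-yl]but-3-en-1-ol | C=C1CC[C@@H]2O[C@@]2(C)CC[C@H]2[C@H]1C[C@]2(C)[C@H](CC=C)O
F2 | step 20 | methacrylate ester of F1 | C=C1CC[C@@H]2O[C@@]2(C)CC[C@H]2[C@H]1C[C@]2(C)[C@H](CC=C)OC(=O)C(C)=C
F0 | step 13 | none | none
F3 | step 6 | (4-iodobut-1-yn-1-yl)trimethylsilane | C[Si](C)(C)C#CCCI
F4 | step 6 | bis[4-(trimethylsilyl)but-3-yn-1-yl]zinc | C[Si](C)(C)C#CCC[Zn]CCC#C[Si](C)(C)C
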